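By the first reading, at 3.00 min, the left-handed substrate of both earlier runs had stopped moving, and its later readings show no trend beyond the scatter. The left-handed product of larch had not: it read 49% there and 43% at 8.00 min, a fall of 6 percentage points against a scatter of 2 points.

in all of them: left-handed substrate 0.052 M; right-handed substrate 0.052 M
- alder: coupling partner 0.76 equiv; run made earlier
- larch: coupling partner 4.4 equiv; run made earlier
- north-west: coupling partner 4.00 equiv; time 80 min
- west: coupling partner 1.00 equiv; time 80 min
- south-west: coupling partner 3.00 equiv; time 80 min
- south: coupling partner 6.00 equiv; time 80 min
- north: coupling partner 2.00 equiv; time 80 min

- alder (time / min: left-handed product / %, left-handed substrate / %): 3.00: 10, 42; 8.00: 13, 38; 15.0: 10, 42; 40.0: 11, 39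
- larch (time / min: left-handed product / %, left-handed substrate / %): 3.00: 49, 9; 8.00: 43, 11; 15.0: 42, 8; 40.0: 43, 13

(each reading ± 2 percentage points)

- coupling partner is single-handed; left-handed substrate and right-handed substrate are mirror images of each other, charged as a racemate, each of them at the stated concentration
- steps under discussion: coupling partner + left-handed substrate -> left-handed product; coupling partner + right-handed substrate -> right-handed product; left-handed substrate <-> right-handed substrate; coupling partner -> decomposed reagent; left-handed product <-> right-handed product
- the handed part of coupling partner does not stay in what it makes, so the products of the two hands are mirror images too

1. all flasks from highest to lowest amount of left-handed product, in percent of the left-handed substrate and right-handed substrate together charged, at 80 min (north-west / west / south-west / south / north)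
2. the amount of left-handed product, in percent of the left-handed substrate and right-handed substrate together charged of the flask you put first, at 80 min
3. the amount of left-handed product, in percent of the left-handed substrate and right-handed substrate together charged of the flask you put last, at 80 min

I averaged each run all the same, so the means below are readings with that fall inside them. Alder averaged 11.0% of left-handed product and 40.2% of left-handed substrate; larch averaged 44.2% and 10.2%. Each pair sums to about the left-handed charge, so I used both readings.

I assumed both hands couple alike, at a rate proportional to the partner present. Summing that chance over the run gives the exposure E:

fraction of each hand converted = 1 − e^(−E)

That puts E at 0.233 for alder and 1.83 for larch. If decomposition is also proportional to the partner, its loss per unit of exposure is constant, W, and the partner balance closes: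

equivalents charged = W·E + 2·(1 − e^(−E))

Alder gives 1.48 and larch 1.48. Their mean, 1.48, is what I carry: the equivalents of coupling partner lost to decomposition per unit of exposure, the waste number.

For west, a straight line through the curve gave a first exposure:

E = 0.287

That line was my weak link, so I corrected it once along the true curve:

west: E = 0.312, left-handed product 13.4%

south: E = 2.78, left-handed product 46.9%

My south stands above my west, and the balance rises steadily with the charge, so my order follows the equivalents.

The forecast reads south > north-west > south-west > north > west, with 47% (44% to 50%) and 14% (11% to 18%): “The reagent must therefore die quickly, with decomposition outrunning coupling.” Its order and top match mine; its low is 14% where mine is 13.4%.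

The flasks gave south > north-west > south-west > north > west, with south at 46.7% and west at 13.3%.

    coupling partner + left-handed substrate → left-handed product (k = 0.310 L mol⁻¹ s⁻¹)
    coupling partner + right-handed substrate → right-handed product (k = 0.200 L mol⁻¹ s⁻¹)
    left-handed substrate ⇌ right-handed substrate (k = 0.110 s⁻¹)
    coupling partner → decomposed reagent (k = 0.0200 s⁻¹)
    left-handed product ⇌ right-handed product (k = 6.70 × 10⁻⁴ s⁻¹)

In west the coupling partner, the limiting reagent, stood at 0% of its charge at 80.0 min, with 73% of the left-handed substrate charged still there. The using up of the partner cost that flask product, and its decomposition, as one part of the shortfall, cost less: west gave 50.0% with the partner held at its charge and 25.0% with decomposition taken away, against 13.3%. The waste number of 1.48, on a flask like south with 1.50 equiv of partner, gives an exposure of 0.489 and a left-handed product of 19.3%. That flask held 19.2% at 80.0 min.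

(The data are simulated with made-up constants; scatter was added.)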